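## Structural features

The target is a linear C1–C12 chain whose C12 ketone is the 3-acyl substituent of a 4-hydroxy-6-methyl-5,6-dihydro-2H-pyran-2-one (O1', C2'–C6'). Chain and ring meet at the C12–C3' bond, so the right-hand end is one enolised, acidic β,β'-tricarbonyl unit. On the left, three stereocentres are contiguous: C3 (S, methyl), C4 (R, secondary hydroxyl) and C5 (S, carrying the hydroxymethyl carbon C5a). C5 is allylic to an (E)-C6=C7 alkene, an isolated methyl centre C9 (R) follows, and the ring carries C6' (R). The fragile parts are the tricarbonyl/lactone, the 1,3-diol, and the allylic C5 methine, which would epimerise or move into conjugation if a carbonyl were ever placed at C4 or C6. C3 comes from an α-branched aldehyde that racemises easily and whose methyl and ethyl arms are too alike to give substrate control. The real difficulty is therefore to set C4 and C5 against C3 by reagent control and to build the E-alkene next to C5 without an enolisable intermediate, while joining two halves of similar size. The array C4(OH)–C5(C5a)–C6=C7 is a syn homoallylic alcohol whose E-alkene points toward C8, which is what an α-substituted, γ-(Z)-substituted allylboronate delivers to an aldehyde with chirality relayed from C7 to C4 and C5.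

## Logic of the disconnections

31 ⇒ 30. Only the two acetal C–O bonds over O4 and O5a are cut. The diol is the last thing released, so the polar tricarbonyl diol is never carried through other chemistry. The forward step must be a mild hydrolysis that leaves lactone, enol and alkene alone.

30 ⇒ 24 + 28. The C12–C3' bond is cut, which separates the whole chain from the ring in one stroke. The gain is full convergence: the tricarbonyl appears only in the penultimate step. The forward step must acylate carbon, not oxygen, at C3' of 28, and 24 must have no other free hydroxyl.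

28 ⇒ 26 ⇒ 25. The lactone bond O1'–C2' is cut, then C3'–C4'. This reduces the ring to a chiral-pool β-hydroxy ester that already holds C6'. The forward steps must not eliminate or invert the C6' carbinol.

24 ⇒ 22 ⇒ 21 ⇒ 20. These are changes of oxidation level and protection only: C12 carboxyl back to a silyl-protected primary alcohol, and the O4–C(acetal) bond back to a free C4 hydroxyl beside a C5a p-methoxybenzyl ether. The benzyl carbon already present becomes the acetal carbon, so no extra protecting group is introduced. The forward oxidation at C12 must spare the acetal and the alkene.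

20 ⇒ 16 + 18. The C4–C5 bond is cut with transposition of the alkene from C6=C7 to C5=C6 (Z) and boron placed at C7. One bond formation joins a C1–C4 piece to a C5–C12 piece, sets C4 and C5 and fixes the E-alkene. C5 is never next to a carbonyl. The forward step demands a geometrically pure (Z)-alkene and an enantiomerically defined C7 in 16, and fresh, unracemised 18.

18 ⇒ 17. Adjustment of oxidation level at C4; C3 is bought. The oxidation must not racemise the α-centre.

16 ⇒ 5 + 13. The C6–C7 bond is cut. C7 becomes a carbamate-bearing CH2 that can be deprotonated enantioselectively, and C5–C6 becomes a (Z)-alkenylboronate. The boron-bearing centre is thus made by reagent control, independent of C9. The forward step needs the diamine enantiomer that removes the pro-S hydrogen, and a 1,2-shift that keeps the Z geometry.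

13 ⇒ 11 ⇒ 8 ⇒ 6. The C6–H and C5–H bonds (cis reduction of the alkynylboronate), the C6–B bond and the benzyl ether O–C bond are cut in turn, ending at a three-carbon alkyne alcohol. The forward reduction must give the Z isomer only, because any E isomer becomes the anti diastereomer after the key step.

5 ⇒ 4 ⇒ 2 ⇒ 1. The O–Si bond, the C12 oxygen (from cleavage of a C12=C bond) and the carbamate C–O bond are cut, ending at a terpene alcohol that supplies C7–C12 with C9 in place. The alkene cleavage is done before C6=C7 exists, so there is no competition between alkenes.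

## Other disconnections considered

Alternative 1: The cut is C8–C9. The (6S)-propanoate A1 of a C1–C8 allylic alcohol (C4/C5a diol as acetonide, terminal C7=C8) would be converted with LiN(iPr)2 and Me3SiCl in THF at −78 °C into the silyl ketene acetal with the methyl group cis to the allylic oxygen. An Ireland–Claisen shift through a chair, with the dioxane substituent on C6 equatorial, would form C8–C9, move the alkene to (E)-C6=C7 and give acid A2. C9 in A2 has the arrangement of the target; its descriptor reads S only because C10 is a carboxyl carbon.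
- In favour: C9 comes from an achiral propanoate and not from a purchased terpene. The step is unimolecular, and no organoboron or diamine chemistry is needed.
- Against: A1 needs C4, C5 and C6 set beforehand and C6 is then destroyed, so the C4–C5 problem is moved, not solved. The C9 ratio would mirror the ketene acetal geometry, and remote C9 epimers would be hard to separate. A2 ends at C10, so C11 and C12 must still be added by reduction, two-carbon olefination and a conjugate reduction that spares C6=C7, with C9 next to a carbonyl on the way.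
- Comparison: on alkene geometry the two plans are equal, since each relies on an equatorial substituent in a chair. On control of C9 purity and on rate (intramolecular) the alternative is the better one. On step economy and convergence the chosen plan is better, because its stereo-defining step is also the union of two halves.

Alternative 2: The cut is the C4–H bond, with C5 equilibrating through the enol. β-Keto ester A3, a mixture of C5 epimers, would be hydrogenated with H2 and RuBr2((R)-BINAP), a divalent ruthenium catalyst, under conditions where the epimers interconvert faster than they are reduced. This would give hydroxy ester A4, which holds C1–C6 and C5a of the target.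
- In favour: the method is catalytic, needs no stoichiometric chiral reagent or cryogenic organolithium, and sets two centres in one step from a simply made substrate. On atom economy and scale it is the better plan.
- Against: high syn selectivity in acyclic reductions of this kind is tied to a coordinating α-substituent, and a benzyloxymethyl group is a weaker director. C3 sits next to the ketone in A3 and could epimerise under the same conditions. The ester carbon C6 of A4 must afterwards be reduced and the resulting carbonyl olefinated to attach C7–C12, which puts C5 next to a carbonyl with a β-oxygen. The benzyl ether cannot be removed by hydrogenolysis once the alkene is present.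
- Comparison: both plans set C4 and C5 together and both override the unbiased C3 centre, so they are equal there. The chosen plan also forms the alkene and joins the halves in the same step, whereas the alternative needs a separate olefination and a change of protecting group, so it is no shorter and is less convergent.

Alternative 3: The cut is C5–C5a. Tin–lithium exchange (n-BuLi, THF, −78 °C) on the (4R,7S,Z)-stannylmethyl ether A5 would give an α-alkoxy carbanion. A [2,3] Wittig–Still shift through a five-membered envelope would bond C5a to C5 on the face from which the C7 oxygen leaves. The C8 chain stays pseudo-equatorial to avoid allylic strain with the Z substituent, so the alkene becomes (E)-C6=C7 and the product is A6.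
- In favour: the shift is unimolecular and fast at low temperature, with no hindered bimolecular encounter; here the alternative is the better one. A6 has the C5a hydroxyl free beside a C4 p-methoxybenzyl ether, so the same oxidative acetal closure would follow, and on that point it equals the chosen plan. C4 is set on its own, so the key step involves no double stereodifferentiation.
- Against: two carbinol centres (C4 and C7) must be made by separate asymmetric steps and C7 is then sacrificed. The step adds one carbon and joins no fragments. It uses stoichiometric organotin and strong base, and a [1,2] shift can compete. A6 ends in a trisubstituted C12 alkene that would have to be cleaved in the presence of C6=C7.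
- Comparison: the two plans share the idea of relaying C7 to C5 with a Z-to-E transposition. The chosen plan forms a skeletal bond between large fragments and sets C4 at the same time, and is several steps shorter.

Key step: step 9

Remarks on the chemistry:
- The tricarbonyl unit is written throughout as the 4-hydroxy-2-pyranone tautomer; other enol forms are the same compound.
- The acetal carbon of 21–24 and 29–30 is taken as the isomer with the aryl group equatorial. It is lost in step 16, so its configuration is of no consequence.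
- The (7R,Z) boronate with the (S)-aldehyde does lead to (4R,5S,E), so the precursor skeleton is kept. (−)-Sparteine is the enantiomer needed.
- The aldehyde gives no useful Felkin reinforcement. Its methyl and ethyl arms are nearly equal, and with a (Z)-γ-substituted allylboron reagent the small intrinsic bias of α-methyl aldehydes is toward the other face. The plan therefore rests on reagent control alone.
- Changes to the precursor's preparation and use: the (Z)-alkenylboronate is made by a route that excludes the E isomer, and 16 is freed of Lewis acid and diamine before the union. The tricarbonyl is built by direct C-acylation, which shortens the linear sequence after the union.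

## Route

Step 1
Reactants: 1 (R)-citronellol
Product: 2 (3R)-3,7-dimethyloct-6-en-1-yl N,N-diisopropylcarbamate
Conditions: iPr2NCOCl, Et3N, CH2Cl2, reflux
Reagents that add atoms: N,N-diisopropylcarbamoyl chloride, ClC(=O)N(C(C)C)C(C)C
Why: Acyl substitution at a hindered carbamoyl chloride by the primary alcohol; the carbamate is the directing and leaving group for step 7 and is inert to ozone, hydride and silylation. The C9 centre is not touched.

Step 2
Reactants: 2 (3R)-3,7-dimethyloct-6-en-1-yl N,N-diisopropylcarbamate
Product: 4 (3R)-6-hydroxy-3-methylhexyl N,N-diisopropylcarbamate, via aldehyde 3 (not isolated)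
Conditions: O3, CH2Cl2/MeOH (4:1), −78 °C; then NaBH4, −78 °C → rt
Reagents that add atoms: ozone, [O-][O+]=O
Why: Ozonolysis (Criegee mechanism) of the only alkene with reductive work-up turns C12 into a primary alcohol. The carbamate survives ozone and borohydride.

Step 3
Reactants: 4 (3R)-6-hydroxy-3-methylhexyl N,N-diisopropylcarbamate
Product: 5 (3R)-3-methyl-6-[(triisopropylsilyl)oxy]hexyl N,N-diisopropylcarbamate
Conditions: TIPSCl, imidazole, DMF, rt
Reagents that add atoms: chlorotriisopropylsilane, CC(C)[Si](Cl)(C(C)C)C(C)C
Why: Silylation of a primary alcohol. The bulky silyl ether withstands s-BuLi, MgBr2 and DDQ and is removed by fluoride in step 11.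

Step 4
Reactants: 6 propargyl alcohol
Product: 8 1-methoxy-4-[(prop-2-yn-1-yloxy)methyl]benzene, via sodium alkoxide 7 (not isolated)
Conditions: NaH, THF, 0 °C; then PMBCl, Bu4NI (cat.), 0 °C → rt
Reagents that add atoms: 4-methoxybenzyl chloride, COc1ccc(CCl)cc1
Why: Williamson ether synthesis; the hydroxyl is far more acidic than the alkyne C–H, so O-alkylation is selective. The p-methoxybenzyl group later supplies the acetal carbon.

Step 5
Reactants: 8 1-methoxy-4-[(prop-2-yn-1-yloxy)methyl]benzene
Product: 11 2-{3-[(4-methoxybenzyl)oxy]prop-1-yn-1-yl}-4,4,5,5-tetramethyl-1,3,2-dioxaborolane, via lithium acetylide 9 (not isolated), via borate complex 10 (not isolated)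
Conditions: n-BuLi, THF, −78 °C; iPrOBpin, −78 °C; then HCl in Et2O, −78 °C → rt
Reagents that add atoms: 2-isopropoxy-4,4,5,5-tetramethyl-1,3,2-dioxaborolane, CC(C)OB1OC(C)(C)C(C)(C)O1
Why: Borylation of a lithium acetylide with an alkoxyboronate. Anhydrous acid collapses the tetracoordinate borate by loss of isopropanol without protodeboronation.

Step 6
Reactants: 11 2-{3-[(4-methoxybenzyl)oxy]prop-1-yn-1-yl}-4,4,5,5-tetramethyl-1,3,2-dioxaborolane
Product: 13 (Z)-2-{3-[(4-methoxybenzyl)oxy]prop-1-en-1-yl}-4,4,5,5-tetramethyl-1,3,2-dioxaborolane, via borylzirconocene 12 (not isolated)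
Conditions: Cp2Zr(H)Cl, THF, rt; then H2O
Reagents that add atoms: none
Why: syn-Hydrozirconation of a 1-alkynylboronate places zirconium on the boron-bearing carbon; protonolysis of the C–Zr bond with retention leaves boron cis to the CH2O group. The Z geometry fixed here becomes the syn C4/C5 relation in step 9.

Step 7
Reactants: 5 (3R)-3-methyl-6-[(triisopropylsilyl)oxy]hexyl N,N-diisopropylcarbamate; 13 (Z)-2-{3-[(4-methoxybenzyl)oxy]prop-1-en-1-yl}-4,4,5,5-tetramethyl-1,3,2-dioxaborolane
Product: 16 2-{(2Z,4R,6R)-1-[(4-methoxybenzyl)oxy]-6-methyl-9-[(triisopropylsilyl)oxy]non-2-en-4-yl}-4,4,5,5-tetramethyl-1,3,2-dioxaborolane, via lithiated carbamate 14 (not isolated), via boronate complex 15 (not isolated)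
Conditions: s-BuLi, (−)-sparteine, Et2O, −78 °C, 5 h; 13 (1.3 equiv), −78 °C, 1 h; MgBr2·OEt2, −78 °C → 35 °C; aqueous work-up, short silica filtration, use at once
Reagents that add atoms: none
Why: Lithiation–borylation: s-BuLi/(−)-sparteine removes the pro-S hydrogen at C7 to give the configurationally stable (S)-organolithium 14, which adds to boron with retention to give 15. The (Z)-alkenyl group then migrates from boron to C7 anti to the departing carbamate (inversion), forming C6–C7 and setting (7R) with the alkene geometry unchanged. MgBr2 assists loss of the carbamate, and removing it and the diamine before step 9 keeps the later addition on the closed, uncatalysed pathway.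

Step 8
Reactants: 17 (S)-2-methylbutan-1-ol
Product: 18 (S)-2-methylbutanal
Conditions: TEMPO (cat.), KBr (cat.), NaOCl, NaHCO3, CH2Cl2/H2O, 0 °C; dried CH2Cl2 solution used the same day
Reagents that add atoms: none
Why: Oxoammonium-mediated oxidation under buffered two-phase conditions stops at the aldehyde and is mild enough to keep the α-centre intact. The volatile, epimerisable aldehyde is not stored.

Step 9
Reactants: 16 2-{(2Z,4R,6R)-1-[(4-methoxybenzyl)oxy]-6-methyl-9-[(triisopropylsilyl)oxy]non-2-en-4-yl}-4,4,5,5-tetramethyl-1,3,2-dioxaborolane; 18 (S)-2-methylbutanal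
Product: 20 (3S,4R,5S,6E,9R)-5-{[(4-methoxybenzyl)oxy]methyl}-3,9-dimethyl-12-[(triisopropylsilyl)oxy]dodec-6-en-4-ol, via borate ester 19 (not isolated)
Conditions: 18 (2 equiv), CH2Cl2, 4 Å MS, rt, 24–48 h; then aq NaHCO3
Reagents that add atoms: none
Why: The carbonyl oxygen of 18 binds the boron of 16 and the allyl unit is delivered through a closed six-membered chair (thermal allylboration of an aldehyde by an α-substituted γ-(Z) allylic pinacol boronate); C4–C5 forms, the alkene moves to C6=C7, boron ends on O4 (19) and work-up frees 20. No ring is formed; the only cyclic array is the transition state. C5 (S) follows from the Z geometry, which puts the CH2OPMB group axial at C5 while the sec-butyl group of the aldehyde sits equatorial, giving the syn C4/C5 relation. An axial C8 chain at C7 would clash 1,3-diaxially with that axial group, so the C8 chain is equatorial; this gives the E-alkene and, with (7R), selects the chair in which the Si face of 18 is attacked, giving C4 (R). The selectivity needed is reagent control over an aldehyde with no useful bias of its own, so it depends on the geometric purity of 13 and the enantiomeric purity of 16. The neutral conditions leave C3 and C9 alone. C5 is created together with the alkene and is never next to a carbonyl.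

Step 10
Reactants: 20 (3S,4R,5S,6E,9R)-5-{[(4-methoxybenzyl)oxy]methyl}-3,9-dimethyl-12-[(triisopropylsilyl)oxy]dodec-6-en-4-ol
Product: 21 (2S,4R,5S)-4-[(S)-butan-2-yl]-2-(4-methoxyphenyl)-5-{(1E,4R)-4-methyl-7-[(triisopropylsilyl)oxy]hept-1-en-1-yl}-1,3-dioxane
Conditions: DDQ, 4 Å MS, CH2Cl2, 0 °C
Reagents that add atoms: none
Why: DDQ oxidises the p-methoxybenzyl ether to an oxocarbenium ion that the C4 hydroxyl traps under anhydrous conditions (oxidative acetal formation). The 1,3-dioxane can place aryl, sec-butyl and alkenyl groups all equatorial, which sets the acetal carbon as drawn and protects O4 and O5a in one operation.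

Step 11
Reactants: 21 (2S,4R,5S)-4-[(S)-butan-2-yl]-2-(4-methoxyphenyl)-5-{(1E,4R)-4-methyl-7-[(triisopropylsilyl)oxy]hept-1-en-1-yl}-1,3-dioxane
Product: 22 (4R,6E)-7-[(2S,4R,5S)-4-((S)-butan-2-yl)-2-(4-methoxyphenyl)-1,3-dioxan-5-yl]-4-methylhept-6-en-1-ol
Conditions: Bu4NF, THF, 0 °C → rt
Reagents that add atoms: none
Why: Fluoride cleaves the Si–O bond; the acetal and alkene are inert to these basic conditions.

Step 12
Reactants: 22 (4R,6E)-7-[(2S,4R,5S)-4-((S)-butan-2-yl)-2-(4-methoxyphenyl)-1,3-dioxan-5-yl]-4-methylhept-6-en-1-ol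
Product: 24 (4R,6E)-7-[(2S,4R,5S)-4-((S)-butan-2-yl)-2-(4-methoxyphenyl)-1,3-dioxan-5-yl]-4-methylhept-6-enoic acid, via aldehyde 23 (not isolated)
Conditions: TEMPO (cat.), NaOCl (cat.), NaClO2, MeCN/phosphate buffer (pH 6.7), 35 °C
Reagents that add atoms: sodium chlorite, [Na+].[O-]Cl=O
Why: Oxoammonium oxidation to aldehyde 23 followed in the same pot by chlorite (Pinnick-type) oxidation, the hypochlorite formed re-oxidising the nitroxyl. The near-neutral buffer protects the acetal, and the only oxidisable hydroxyl is the primary one.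

Step 13
Reactants: 25 methyl (R)-3-hydroxybutanoate
Product: 26 tert-butyl (R)-5-hydroxy-3-oxohexanoate
Conditions: tBuOAc, LiN(iPr)2 (3.5 equiv), THF, −78 → −20 °C; then aq NH4Cl
Reagents that add atoms: tert-butyl acetate, CC(=O)OC(C)(C)C
Why: Crossed Claisen condensation: excess ester enolate first forms the C6' alkoxide, which protects against elimination, then acylates at the methyl ester to form C3'–C4'. The carbinol centre is not involved.

Step 14
Reactants: 26 tert-butyl (R)-5-hydroxy-3-oxohexanoate
Product: 28 (R)-4-hydroxy-6-methyl-5,6-dihydro-2H-pyran-2-one, via hydroxy keto acid 27 (not isolated)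
Conditions: CF3CO2H, CH2Cl2, rt
Reagents that add atoms: none
Why: Acidolysis of the tert-butyl ester and δ-lactonisation of hydroxy acid 27 close O1'–C2'. The C6' oxygen keeps its bond to carbon, so the configuration is retained.

Step 15
Reactants: 24 (4R,6E)-7-[(2S,4R,5S)-4-((S)-butan-2-yl)-2-(4-methoxyphenyl)-1,3-dioxan-5-yl]-4-methylhept-6-enoic acid; 28 (R)-4-hydroxy-6-methyl-5,6-dihydro-2H-pyran-2-one
Product: 30 (R)-3-{(4R,6E)-7-[(2S,4R,5S)-4-((S)-butan-2-yl)-2-(4-methoxyphenyl)-1,3-dioxan-5-yl]-4-methylhept-6-enoyl}-4-hydroxy-6-methyl-5,6-dihydro-2H-pyran-2-one, via enol ester 29 (not isolated)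
Conditions: DCC, DMAP, CH2Cl2, 0 °C → rt
Reagents that add atoms: none
Why: Carbodiimide esterification at the enolic oxygen gives 29; DMAP then mediates an O-to-C acyl shift (Fries-type rearrangement through an acylpyridinium/dione enolate pair) to the more stable C3'-acyl tricarbonyl, forming C12–C3'. The enol is the only free hydroxyl, and no stereocentre is involved.

Step 16
Reactants: 30 (R)-3-{(4R,6E)-7-[(2S,4R,5S)-4-((S)-butan-2-yl)-2-(4-methoxyphenyl)-1,3-dioxan-5-yl]-4-methylhept-6-enoyl}-4-hydroxy-6-methyl-5,6-dihydro-2H-pyran-2-one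
Product: 31 (R)-4-hydroxy-3-[(4R,6E,8S,9R,10S)-9-hydroxy-8-(hydroxymethyl)-4,10-dimethyldodec-6-enoyl]-6-methyl-5,6-dihydro-2H-pyran-2-one
Conditions: AcOH/THF/H2O (4:1:1), 40 °C
Reagents that add atoms: none
Why: Acid-catalysed hydrolysis of the electron-rich arylidene acetal frees O4 and O5a. Lactone, tricarbonyl and alkene tolerate dilute acetic acid, and no C–O bond at a stereocentre is broken.

## Compound list

1 | (R)-citronellol, (3R)-3,7-dimethyloct-6-en-1-ol | CC(C)=CCC[C@@H](C)CCO | starting material
2 | (3R)-3,7-dimethyloct-6-en-1-yl N,N-diisopropylcarbamate | CC(C)=CCC[C@@H](C)CCOC(=O)N(C(C)C)C(C)C | intermediate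
3 | (3R)-3-methyl-6-oxohexyl N,N-diisopropylcarbamate (not isolated) | O=CCC[C@@H](C)CCOC(=O)N(C(C)C)C(C)C | intermediate
4 | (3R)-6-hydroxy-3-methylhexyl N,N-diisopropylcarbamate | OCCC[C@@H](C)CCOC(=O)N(C(C)C)C(C)C | intermediate
5 | (3R)-3-methyl-6-[(triisopropylsilyl)oxy]hexyl N,N-diisopropylcarbamate | CC(C)[Si](OCCC[C@@H](C)CCOC(=O)N(C(C)C)C(C)C)(C(C)C)C(C)C | intermediate
6 | propargyl alcohol | OCC#C | starting material
7 | sodium prop-2-yn-1-olate (not isolated) | [Na+].[O-]CC#C | intermediate
8 | 1-methoxy-4-[(prop-2-yn-1-yloxy)methyl]benzene | COc1ccc(COCC#C)cc1 | intermediate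
9 | {3-[(4-methoxybenzyl)oxy]prop-1-yn-1-yl}lithium (not isolated) | [Li]C#CCOCc1ccc(OC)cc1 | intermediate
10 | lithium isopropoxy{3-[(4-methoxybenzyl)oxy]prop-1-yn-1-yl}(pinacolato)borate (not isolated) | [Li+].COc1ccc(COCC#C[B-]2(OC(C)C)OC(C)(C)C(C)(C)O2)cc1 | intermediate
11 | 2-{3-[(4-methoxybenzyl)oxy]prop-1-yn-1-yl}-4,4,5,5-tetramethyl-1,3,2-dioxaborolane | COc1ccc(COCC#CB2OC(C)(C)C(C)(C)O2)cc1 | intermediate
12 | chlorobis(cyclopentadienyl){(E)-3-[(4-methoxybenzyl)oxy]-1-(pinacolatoboryl)prop-1-en-1-yl}zirconium, boron cis to the CH2O group (not isolated) | COc1ccc(COC/C=C(\B2OC(C)(C)C(C)(C)O2)[Zr](Cl)(C3C=CC=C3)C3C=CC=C3)cc1 | intermediate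
13 | (Z)-2-{3-[(4-methoxybenzyl)oxy]prop-1-en-1-yl}-4,4,5,5-tetramethyl-1,3,2-dioxaborolane | COc1ccc(COC/C=C\B2OC(C)(C)C(C)(C)O2)cc1 | intermediate
14 | (1S,3R)-1-lithio-3-methyl-6-[(triisopropylsilyl)oxy]hexyl N,N-diisopropylcarbamate, as its (−)-sparteine complex (not isolated) | [Li][C@H](OC(=O)N(C(C)C)C(C)C)C[C@H](C)CCCO[Si](C(C)C)(C(C)C)C(C)C | intermediate
15 | lithium boronate complex: boron carries pinacolate, the (Z)-alkenyl group of 13 and the (1S)-1-(carbamoyloxy)alkyl group of 14 (not isolated) | [Li+].COc1ccc(COC/C=C\[B-]2([C@H](OC(=O)N(C(C)C)C(C)C)C[C@H](C)CCCO[Si](C(C)C)(C(C)C)C(C)C)OC(C)(C)C(C)(C)O2)cc1 | intermediate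
16 | 2-{(2Z,4R,6R)-1-[(4-methoxybenzyl)oxy]-6-methyl-9-[(triisopropylsilyl)oxy]non-2-en-4-yl}-4,4,5,5-tetramethyl-1,3,2-dioxaborolane (the (7R,Z) allylboronate) | COc1ccc(COC/C=C\[C@H](B2OC(C)(C)C(C)(C)O2)C[C@H](C)CCCO[Si](C(C)C)(C(C)C)C(C)C)cc1 | intermediate
17 | (S)-2-methylbutan-1-ol | CC[C@H](C)CO | starting material
18 | (S)-2-methylbutanal | CC[C@H](C)C=O | intermediate
19 | pinacol borate ester at O4 of 20 (not isolated) | CC[C@H](C)[C@@H](OB1OC(C)(C)C(C)(C)O1)[C@@H](/C=C/C[C@H](C)CCCO[Si](C(C)C)(C(C)C)C(C)C)COCc1ccc(OC)cc1 | intermediate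
20 | (3S,4R,5S,6E,9R)-5-{[(4-methoxybenzyl)oxy]methyl}-3,9-dimethyl-12-[(triisopropylsilyl)oxy]dodec-6-en-4-ol | CC[C@H](C)[C@@H](O)[C@@H](/C=C/C[C@H](C)CCCO[Si](C(C)C)(C(C)C)C(C)C)COCc1ccc(OC)cc1 | intermediate
21 | (2S,4R,5S)-4-[(S)-butan-2-yl]-2-(4-methoxyphenyl)-5-{(1E,4R)-4-methyl-7-[(triisopropylsilyl)oxy]hept-1-en-1-yl}-1,3-dioxane | CC[C@H](C)[C@H]1O[C@@H](c2ccc(OC)cc2)OC[C@@H]1/C=C/C[C@H](C)CCCO[Si](C(C)C)(C(C)C)C(C)C | intermediate
22 | (4R,6E)-7-[(2S,4R,5S)-4-((S)-butan-2-yl)-2-(4-methoxyphenyl)-1,3-dioxan-5-yl]-4-methylhept-6-en-1-ol | CC[C@H](C)[C@H]1O[C@@H](c2ccc(OC)cc2)OC[C@@H]1/C=C/C[C@H](C)CCCO | intermediate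
23 | (4R,6E)-7-[(2S,4R,5S)-4-((S)-butan-2-yl)-2-(4-methoxyphenyl)-1,3-dioxan-5-yl]-4-methylhept-6-enal (not isolated) | CC[C@H](C)[C@H]1O[C@@H](c2ccc(OC)cc2)OC[C@@H]1/C=C/C[C@H](C)CCC=O | intermediate
24 | (4R,6E)-7-[(2S,4R,5S)-4-((S)-butan-2-yl)-2-(4-methoxyphenyl)-1,3-dioxan-5-yl]-4-methylhept-6-enoic acid | CC[C@H](C)[C@H]1O[C@@H](c2ccc(OC)cc2)OC[C@@H]1/C=C/C[C@H](C)CCC(=O)O | intermediate
25 | methyl (R)-3-hydroxybutanoate | COC(=O)C[C@@H](C)O | starting material
26 | tert-butyl (R)-5-hydroxy-3-oxohexanoate | CC(C)(C)OC(=O)CC(=O)C[C@@H](C)O | intermediate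
27 | (R)-5-hydroxy-3-oxohexanoic acid (not isolated) | OC(=O)CC(=O)C[C@@H](C)O | intermediate
28 | (R)-4-hydroxy-6-methyl-5,6-dihydro-2H-pyran-2-one | C[C@@H]1CC(O)=CC(=O)O1 | intermediate
29 | (R)-6-methyl-2-oxo-5,6-dihydro-2H-pyran-4-yl ester of acid 24 (not isolated) | CC[C@H](C)[C@H]1O[C@@H](c2ccc(OC)cc2)OC[C@@H]1/C=C/C[C@H](C)CCC(=O)OC1=CC(=O)O[C@H](C)C1 | intermediate
30 | (R)-3-{(4R,6E)-7-[(2S,4R,5S)-4-((S)-butan-2-yl)-2-(4-methoxyphenyl)-1,3-dioxan-5-yl]-4-methylhept-6-enoyl}-4-hydroxy-6-methyl-5,6-dihydro-2H-pyran-2-one | CC[C@H](C)[C@H]1O[C@@H](c2ccc(OC)cc2)OC[C@@H]1/C=C/C[C@H](C)CCC(=O)C1=C(O)C[C@@H](C)OC1=O | intermediate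
31 | (R)-4-hydroxy-3-[(4R,6E,8S,9R,10S)-9-hydroxy-8-(hydroxymethyl)-4,10-dimethyldodec-6-enoyl]-6-methyl-5,6-dihydro-2H-pyran-2-one | CC[C@H](C)[C@@H](O)[C@@H](/C=C/C[C@H](C)CCC(=O)C1=C(O)C[C@@H](C)OC1=O)CO | target

## Step count and uncertain steps

Total step count: 16. Longest linear sequence: 10 steps (steps 1, 2, 3, 7, 9, 10, 11, 12, 15, 16; the branch through steps 4, 5, 6 is equally long).

**Step 9 (key step).** The union is bimolecular between a hindered α,γ-disubstituted allylboronate and an α-branched, volatile aldehyde. A slow reaction would give time for racemisation or loss of the aldehyde and for allylic isomerisation of the boron reagent. Facial selection rests entirely on the reagent, so any E isomer carried from step 6 or any erosion at C7 in step 7 would appear as diastereomers that differ little from the product. The fallback builds C4/C5 by epoxide chemistry and the alkene by metathesis; it sets out from 18 (and from 5 for the partner) and rejoins the route at 21.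
- Wittig olefination of 18 (Ph3P=CHCO2Et, CH2Cl2, rt) would give ethyl (S,E)-4-methylhex-2-enoate F1.
- Reduction (iBu2AlH, CH2Cl2, −78 °C) would give (S,E)-4-methylhex-2-en-1-ol F2.
- Sharpless asymmetric epoxidation (Ti(OiPr)4, D-(−)-diethyl tartrate, tBuOOH, 4 Å MS, CH2Cl2, −20 °C) would give [(2R,3R)-3-((S)-butan-2-yl)oxiran-2-yl]methanol F3.
- Vinylmagnesium bromide with catalytic CuI should open the epoxide at the carbon that becomes C5, away from the branched side and with inversion, giving (2S,3R,4S)-2-ethenyl-4-methylhexane-1,3-diol F4.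
- 4-Methoxybenzaldehyde dimethyl acetal with pyridinium tosylate would convert F4 into (2S,4R,5S)-4-((S)-butan-2-yl)-5-ethenyl-2-(4-methoxyphenyl)-1,3-dioxane F5.
- For the partner, LiAlH4 (THF, reflux) would remove the carbamate of 5 to give (R)-3-methyl-6-[(triisopropylsilyl)oxy]hexan-1-ol F6; Dess–Martin oxidation would give (R)-3-methyl-6-[(triisopropylsilyl)oxy]hexanal F7; Ph3P=CH2 would give (R)-triisopropyl[(4-methylhept-6-en-1-yl)oxy]silane F8.
- Cross-metathesis of F5 with excess F8 (second-generation Hoveyda–Grubbs catalyst RuCl2(H2IMes)(=CH–C6H4–2-OiPr), CH2Cl2, 40 °C) should give the E-alkene 21.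

**Step 7.** Deprotonation may be incomplete, or the diamine-bound organolithium may add sluggishly to the hindered (Z)-alkenylboronate, so that borate formation reverses or the 1,2-shift is outrun by decomposition on warming. The fallback sets out from 5 and rejoins at 16. The same deprotonation is quenched with Me3SnCl to give (1S,3R)-3-methyl-6-[(triisopropylsilyl)oxy]-1-(trimethylstannyl)hexyl N,N-diisopropylcarbamate F9. This can be purified and its enantiomeric purity checked. Tin–lithium exchange (n-BuLi, Et2O, −78 °C, retention) then regenerates 14 free of diamine for borylation with 13 and rearrangement to 16.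

**Step 6.** Hydrozirconation may be incomplete, or the alkenyl metal may isomerise, which would contaminate 13 with the E isomer. The fallback sets out from 8 and rejoins at 13. Rhodium-catalysed trans-hydroboration of the terminal alkyne ([Rh(cod)Cl]2, P(iPr)3, Et3N, HBpin, cyclohexane, rt) gives the (Z)-alkenylboronate by formal anti addition through a metal vinylidene. It makes no compound outside the list (entry F0).

**Step 15.** The acylation may stop at the enol ester, or the activated acid may rearrange to an N-acylurea faster than the O-to-C shift. The fallback closes the ring last (Dieckmann); it sets out from 24 and rejoins at 30.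
- Meldrum's acid with DCC and DMAP would give 5-{(4R,6E)-7-[(2S,4R,5S)-4-((S)-butan-2-yl)-2-(4-methoxyphenyl)-1,3-dioxan-5-yl]-1-hydroxy-4-methylhept-6-en-1-ylidene}-2,2-dimethyl-1,3-dioxane-4,6-dione F10.
- Heating F10 with 25 in toluene at 80 °C would give methyl (R)-3-({(6R,8E)-9-[(2S,4R,5S)-4-((S)-butan-2-yl)-2-(4-methoxyphenyl)-1,3-dioxan-5-yl]-6-methyl-3-oxonon-8-enoyl}oxy)butanoate F11.
- KOtBu in tBuOH/THF would effect Dieckmann closure of C3' onto the methyl ester to give 30.

**Step 10.** Adventitious water would divert the oxocarbenium ion to over-oxidation or to simple loss of the benzyl group, and acetal formation would be incomplete. The fallback sets out from 20 and rejoins at 21. DDQ in wet CH2Cl2 (pH 7 buffer) is used deliberately to give (3S,4R,5S,6E,9R)-5-(hydroxymethyl)-3,9-dimethyl-12-[(triisopropylsilyl)oxy]dodec-6-en-4-ol F12, which is re-protected with 4-methoxybenzaldehyde dimethyl acetal and pyridinium tosylate.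

## Further compounds

F1 | step 9 | ethyl (S,E)-4-methylhex-2-enoate | CC[C@H](C)/C=C/C(=O)OCC
F2 | step 9 | (S,E)-4-methylhex-2-en-1-ol | CC[C@H](C)/C=C/CO
F3 | step 9 | [(2R,3R)-3-((S)-butan-2-yl)oxiran-2-yl]methanol | CC[C@H](C)[C@H]1O[C@@H]1CO
F4 | step 9 | (2S,3R,4S)-2-ethenyl-4-methylhexane-1,3-diol | CC[C@H](C)[C@@H](O)[C@@H](C=C)CO
F5 | step 9 | (2S,4R,5S)-4-((S)-butan-2-yl)-5-ethenyl-2-(4-methoxyphenyl)-1,3-dioxane | CC[C@H](C)[C@H]1O[C@@H](c2ccc(OC)cc2)OC[C@@H]1C=C
F6 | step 9 | (R)-3-methyl-6-[(triisopropylsilyl)oxy]hexan-1-ol | CC(C)[Si](OCCC[C@@H](C)CCO)(C(C)C)C(C)C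
F7 | step 9 | (R)-3-methyl-6-[(triisopropylsilyl)oxy]hexanal | CC(C)[Si](OCCC[C@@H](C)CC=O)(C(C)C)C(C)C
F8 | step 9 | (R)-triisopropyl[(4-methylhept-6-en-1-yl)oxy]silane | CC(C)[Si](OCCC[C@@H](C)CC=C)(C(C)C)C(C)C
F9 | step 7 | (1S,3R)-3-methyl-6-[(triisopropylsilyl)oxy]-1-(trimethylstannyl)hexyl N,N-diisopropylcarbamate | C[Sn](C)(C)[C@H](OC(=O)N(C(C)C)C(C)C)C[C@H](C)CCCO[Si](C(C)C)(C(C)C)C(C)C
F0 | step 6 | none | none
F10 | step 15 | 5-{(4R,6E)-7-[(2S,4R,5S)-4-((S)-butan-2-yl)-2-(4-methoxyphenyl)-1,3-dioxan-5-yl]-1-hydroxy-4-methylhept-6-en-1-ylidene}-2,2-dimethyl-1,3-dioxane-4,6-dione | CC[C@H](C)[C@H]1O[C@@H](c2ccc(OC)cc2)OC[C@@H]1/C=C/C[C@H](C)CCC(O)=C1C(=O)OC(C)(C)OC1=O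
F11 | step 15 | methyl (R)-3-({(6R,8E)-9-[(2S,4R,5S)-4-((S)-butan-2-yl)-2-(4-methoxyphenyl)-1,3-dioxan-5-yl]-6-methyl-3-oxonon-8-enoyl}oxy)butanoate | CC[C@H](C)[C@H]1O[C@@H](c2ccc(OC)cc2)OC[C@@H]1/C=C/C[C@H](C)CCC(=O)CC(=O)O[C@H](C)CC(=O)OC
F12 | step 10 | (3S,4R,5S,6E,9R)-5-(hydroxymethyl)-3,9-dimethyl-12-[(triisopropylsilyl)oxy]dodec-6-en-4-ol | CC[C@H](C)[C@@H](O)[C@@H](/C=C/C[C@H](C)CCCO[Si](C(C)C)(C(C)C)C(C)C)CO
A1 | alternative 1 | (S)-1-[(4R,5S)-4-((S)-butan-2-yl)-2,2-dimethyl-1,3-dioxan-5-yl]prop-2-en-1-yl propanoate (the (6S)-propanoate, target numbering) | CC[C@H](C)[C@H]1OC(C)(C)OC[C@@H]1[C@@H](OC(=O)CC)C=C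
A2 | alternative 1 | (2S,4E)-5-[(4R,5S)-4-((S)-butan-2-yl)-2,2-dimethyl-1,3-dioxan-5-yl]-2-methylpent-4-enoic acid (C1–C10 acid) | CC[C@H](C)[C@H]1OC(C)(C)OC[C@@H]1/C=C/C[C@H](C)C(=O)O
A3 | alternative 2 | methyl (4S)-2-[(benzyloxy)methyl]-4-methyl-3-oxohexanoate, mixture of C2 epimers | CC[C@H](C)C(=O)C(C(=O)OC)COCc1ccccc1
A4 | alternative 2 | methyl (2S,3R,4S)-2-[(benzyloxy)methyl]-3-hydroxy-4-methylhexanoate | CC[C@H](C)[C@@H](O)[C@@H](C(=O)OC)COCc1ccccc1
A5 | alternative 3 | tributyl({[(3S,4R,5Z,7S,9R)-4-[(4-methoxybenzyl)oxy]-3,9,13-trimethyltetradeca-5,12-dien-7-yl]oxy}methyl)stannane | CC[C@H](C)[C@@H](OCc1ccc(OC)cc1)/C=C\[C@@H](OC[Sn](CCCC)(CCCC)CCCC)C[C@H](C)CCC=C(C)C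
A6 | alternative 3 | (2S,3R,4S)-2-[(1E,4R)-4,8-dimethylnona-1,7-dien-1-yl]-3-[(4-methoxybenzyl)oxy]-4-methylhexan-1-ol | CC[C@H](C)[C@@H](OCc1ccc(OC)cc1)[C@@H](/C=C/C[C@H](C)CCC=C(C)C)CO
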